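| setting | alder | cedar | maple | flask |
|---|---|---|---|---|
| starting material | 1 mM | 1 mM | 1 mM | 1.0 mM |
| partner | 1.2 mM | 5 mM | 2.5 mM | 2.50 mM |
| free catalyst | 99 µM | 99 µM | 200 µM | 99 µM |
| remark | run made earlier | run made earlier | run made earlier |  |

| run | time / min | target / % | starting material / % |
|---|---|---|---|
| alder | 1.00 | 10.1 | 81.1 |
| alder | 3.00 | 15.5 | 76.9 |
| alder | 5.00 | 15.4 | 77.5 |
| alder | 8.00 | 17.6 | 76.0 |
| alder | 10.0 | 16.1 | 76.4 |
| alder | 15.0 | 16.0 | 76.8 |
| alder | 20.0 | 15.5 | 76.4 |
| cedar | 1.33 | 20.6 | 71.0 |
| cedar | 2.00 | 27.7 | 64.3 |
| cedar | 3.00 | 31.1 | 62.1 |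
| cedar | 5.00 | 31.3 | 60.2 |
| cedar | 8.00 | 30.4 | 62.5 |
| cedar | 12.0 | 31.3 | 62.2 |
| cedar | 20.0 | 28.5 | 62.9 |
| maple | 4.00 | 41.1 | 42.7 |
| maple | 8.00 | 41.8 | 44.2 |
| maple | 10.0 | 42.3 | 46.4 |
| maple | 15.0 | 44.2 | 44.3 |
| maple | 20.0 | 43.8 | 44.5 |

(scatter of a reading: 1 percentage point)

- candidate steps: starting material + free catalyst <-> catalyst intermediate A; partner + catalyst intermediate A -> catalyst intermediate B; catalyst intermediate B <-> by-product + catalyst intermediate C; catalyst intermediate C -> free catalyst + target; partner -> decomposed reagent
- what is bound to the catalyst counts as converted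

- factor on the rate of making target when 20 % of the starting material are converted if free catalyst is charged twice over
- factor on the rate when 20 % of the starting material are converted if free catalyst is charged at 1000 µM instead

Start at early times. After 1.00 min the alder run shows 10.1 % target and 81.1 % starting material. So 88.0 µM is missing, against 99 µM of catalyst charged. Read that as starting material sitting on catalyst. Then see the stall: alder ends near 76.4 % starting material, so look to the partner.

Keep the books on partner in the flask, which holds 2.50 mM. Entry one is target, and each target costs one partner. Over the last 3 readings alder stands at 15.9 % and cedar at 30.1 %. My own interpolation, straight in ln c(partner), gives 0.232 mM. Entry two is catalyst: I take it to rest at the stall as catalyst intermediate A, which carries no partner, so book nothing. Entry three is decomposed reagent, the remainder, 2.27 mM. The books close with 9.28 % of the partner in target, and partner is the limiting reagent.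

Now take the mark. It is 200 µM converted, and the flask charges 99 µM of catalyst, which leaves 101 µM. Call this the turnover debt: the target that has to exist at the mark even with each catalyst holding one starting material. It is 43.5 % of entry one. Doubling the charge cuts it to 2.00 µM, and 1000 µM gives −800 µM. A negative debt lets the mark fall before any target is owed. So I expect a factor below one at 1000 µM, and I give no figure.

The forecast gives 2.5 for the doubled charge and 0.15 at 1000 µM, where the mark is “reached during the binding burst, before turnover starts”.

The simulation gives 2.27 and 0.0528, so the forecast's second factor is 2.84 times the simulated one.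

    starting material + free catalyst ⇌ catalyst intermediate A (K = 4200 M⁻¹, k = 330 M⁻¹ s⁻¹)
    partner + catalyst intermediate A → catalyst intermediate B (k = 140 M⁻¹ s⁻¹)
    catalyst intermediate B ⇌ by-product + catalyst intermediate C (K = 6.40 × 10⁻⁴ M, k = 0.0510 s⁻¹)
    catalyst intermediate C → free catalyst + target (k = 0.360 s⁻¹)
    partner → decomposed reagent (k = 0.0330 s⁻¹)

The flask passes its mark at 0.810 min, making target at 0.143 mM min⁻¹. Its debt at the mark is 101 µM. Reckoned the same way at 1.50 min, with 73.0 % starting material left in the flask, the debt is 171 µM, and target then stands at 192 µM, more than that debt. The 1000 µM charge has a debt of −800 µM, and at its mark target is made at 0.00755 mM min⁻¹.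

Readings and results were computed for an exercise, and the scatter is random.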